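The data are simulated with made-up constants; scatter was added.

At 4.0 d, when you read this flask, you want to know how much target stands in it and whether any option still pays.

| setting | spring | noon | flask |
|---|---|---|---|
| starting material | 0.10 M | 0.10 M | 0.10 M |
| second substrate | 1 equiv | 1 equiv | 1.00 equiv |
| free enzyme | 5.4 × 10⁻⁴ mol% | 5.4 × 10⁻⁴ mol% | 5.4 × 10⁻⁴ mol% |
| temperature | 30 °C | 25 °C | 30 °C |
| remark | the very flask that is asked about, followed so far | run made earlier |  |
| time |  |  | 4.0 d |

- spring (time / d: target / %, starting material / %): 0.625: 46, 46; 1.25: 69, 11; 2.08: 80, 2; 2.50: 82, 3; 3.00: 80, 2
- noon (time / d: target / %, starting material / %): 0.625: 33, 65; 1.25: 57, 28; 2.08: 76, 9; 2.50: 81, 0; 3.00: 83, 0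

(readings scatter by 1.5 percentage points)

- alpha: change nothing and wait 30 h more
- zeta: at 4.0 d raise the temperature by 15 K, then wait 30 h
- theta: at 4.0 d add free enzyme, 50.0% of the amount charged, then wait 30 h
- delta: at 4.0 d add second substrate, 100% of the amount charged, then wait 30 h
- eta: at 4.0 d take out 90% of the target then present, then wait 30 h

- removed target is counted in
- additions bring no volume worth counting

1. target, in percent of the starting material first charged, at 4.0 d
2. the option that brings most further target ("none" if no option brings more than 2 percentage points) (alpha / zeta / theta / delta / eta / none)
3. target present, with what was taken out counted in, in percent of the starting material first charged, after delta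
4. target present, with what was taken out counted in, in percent of the starting material first charged, after eta

First, is this flask still making target? The spring run is this flask followed so far, and its target reads 80%, 82% and 80% from 2.08 d to 3.00 d, with a scatter of 1.5 percentage points. That is a plateau, so I take its mean, 80.7%, as the target at the time of reading.

Second, what became of the charge? Over those 3 readings the starting material averages 2.33% of the charge. Dividing target by the fraction consumed gives the converted share, the selectivity: 82.6%. The other 17.4% of what was consumed appears in these readings neither as target nor as starting material.

Third, what is left to win? If further target must come from starting material still present, the headroom is that remaining fraction times the converted share: 1.9 points. This reading is less than the 2 points an option must bring, though by less than the scatter of 1.5 points, and it was taken before 4.0 d. With that caution, the question for this flask has changed from how fast it runs to how much remains. I therefore reckon that no option clears the mark, and that delta and eta end between 80.7% and 82.6%.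

The forecast gives 81% now, none as the best option, 82% after delta and 82.5% after eta, holding that “the reaction has finished, not stalled”.

The flask gives 81.3% now, none as the best option, 81.3% after delta and 81.3% after eta.

    free enzyme → unfolded enzyme (k = 0.00208 h⁻¹, Ea = 195 kJ mol⁻¹)
    starting material + free enzyme ⇌ first complex (K = 23.0 L mol⁻¹, k = 2.10 × 10⁷ L mol⁻¹ h⁻¹, Ea = 35.0 kJ mol⁻¹, ΔH = −21.0 kJ mol⁻¹)
    first complex → loaded enzyme + first product (k = 10800 h⁻¹, Ea = 70.0 kJ mol⁻¹)
    second substrate + loaded enzyme ⇌ second complex (K = 19.5 L mol⁻¹, k = 1.77 × 10⁶ L mol⁻¹ h⁻¹, Ea = 38.0 kJ mol⁻¹, ΔH = −43.0 kJ mol⁻¹)
    second complex → free enzyme + target (k = 94000 h⁻¹, Ea = 62.0 kJ mol⁻¹)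
    starting material + first product → side product (k = 0.439 L mol⁻¹ h⁻¹, Ea = 86.0 kJ mol⁻¹)
    (constants at 30 °C)

Half of the turnover of the step from first complex to loaded enzyme and first product is done by 0.543 d, earlier than the reading at 4.0 d. At 4.00 d the starting material, the limiting reagent, stands in this flask at 0%, so the headroom reckoned with the converted share is 0 points, while 85.2% of the catalyst can still turn over.

In the neighbour charged with 2.2 × 10⁻⁴ mol% of free enzyme, 1.7% of the starting material remains, so the converted share read in the spring run gives 81.2% target and a headroom of 1.4 points. The computed neighbour holds 70.0% target and 28.4% side product, a converted share of 71.2%, which is less than the one read in the spring run, so that share does not carry over to this neighbour.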